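**Retrosynthetic overview**
1. Target 36 ⇐ global O‑debenzylation of 35; the lower chroman is joined last by a stereoretentive sp2–sp3 coupling of aryl bromide 28 with (S)‑3‑borylchroman 32.
2. 28 ⇐ trans‑lactone 26 ⇐ 2,4‑diaryl‑4H‑chromene 23 by an oxidative 2→3 aryl shift (flavonoid → isoflavonoid skeleton); this forms the C3–ring B bond, and C3 is then equilibrated trans to C4.
3. 23 ⇐ o‑quinone methide (from benzhydrol 20) + enamide 10 under a chiral phosphoric acid; this closes the upper pyran ring and sets C4.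
4. 20 ⇐ 3‑(benzyloxy)phenol 2 + aldehyde 18 (ring M from 3‑bromophenol; the CHO carbon becomes C4, which fixes the ring M substitution pattern); 10 ⇐ 1,4‑benzoquinone (ring B).
5. Ring order: rings A, B, M and D are bought as C6 units; the upper pyran ring is formed in step 10, the lower pyran ring separately in step 14, and the two halves are joined in step 16.

Assumption: where the sense of induction of a chiral catalyst (steps 10 and 15) cannot be fixed on paper, the catalyst enantiomer that gives the stated configuration is used.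

**Route**

Step 1
Reactants: 1 resorcinol
Product: 2 3-(benzyloxy)phenol
Conditions: resorcinol (2 equiv), BnBr (1 equiv), K2CO3, acetone, 56 °C
Reagents that add atoms: benzyl bromide, BrCc1ccccc1
Why: Williamson etherification; the excess of diol holds it at the monoether.

Step 2
Reactants: 3 1,4-benzoquinone
Product: 4 benzene-1,2,4-triyl triacetate
Conditions: Ac2O, H2SO4 (cat.), 40–50 °C
Reagents that add atoms: acetic anhydride, CC(=O)OC(C)=O
Why: Thiele–Winstein acetoxylation (conjugate addition of acetate to the protonated quinone, enolisation, O‑acetylation).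

Step 3
Reactants: 4 benzene-1,2,4-triyl triacetate
Product: 6 1-(2,4,5-trihydroxyphenyl)ethan-1-one, via Fries diacetate 5 (not isolated)
Conditions: BF3·OEt2 (3 equiv), AcOH, 95 °C; then H2O, 60 °C
Reagents that add atoms: none
Why: Fries rearrangement to the only ring position that is ortho and para to oxygen without lying between two substituents, then hydrolysis of the remaining aryl acetates.

Step 4
Reactants: 6 1-(2,4,5-trihydroxyphenyl)ethan-1-one
Product: 8 1-[2-(benzyloxy)-4,5-dimethoxyphenyl]ethan-1-one, via dimethyl ether 7 (not isolated)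
Conditions: MeI (2.1 equiv), K2CO3, acetone, 40 °C; then BnBr (1.3 equiv), K2CO3, DMF, 70 °C
Reagents that add atoms: iodomethane, CI; benzyl bromide, BrCc1ccccc1
Why: Williamson etherification in chelation‑controlled order; the 2‑OH hydrogen‑bonded to the ketone is alkylated last, so MeI caps the 4‑ and 5‑OH and BnBr then caps the 2‑OH.

Step 5
Reactants: 8 1-[2-(benzyloxy)-4,5-dimethoxyphenyl]ethan-1-one
Product: 10 N-{1-[2-(benzyloxy)-4,5-dimethoxyphenyl]ethenyl}acetamide, via ketimine 9 (not isolated)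
Conditions: NH3 (7 M in MeOH), Ti(OiPr)4 (2 equiv), rt; evaporate; then Ac2O, Et3N, toluene, 0 °C to rt
Reagents that add atoms: ammonia, N; acetic anhydride, CC(=O)OC(C)=O
Why: Ti‑mediated condensation to the N–H ketimine, then N‑acylation and tautomerisation to the enamide.

Step 6
Reactants: 11 3-bromophenol
Product: 14 5-bromobenzene-1,3-diol, via silyl ether 12 (not isolated), via aryl boronate 13 (not isolated)
Conditions: (Me3Si)2NH (0.6 equiv), 80 °C; then [Ir(OMe)(cod)]2 (1 mol %), 4,4'-di-tert-butyl-2,2'-bipyridine (2 mol %), B2pin2, THF, 80 °C; then KHSO5 (Oxone), acetone/H2O, rt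
Reagents that add atoms: potassium peroxymonosulfate, [K+].[O-]S(=O)(=O)OO
Why: sterically controlled Ir‑catalysed C–H borylation goes to the only C–H that is meta to both Br and OSiMe3, and oxidation of C–B (with loss of the silyl group) gives the phenol.

Step 7
Reactants: 14 5-bromobenzene-1,3-diol
Product: 16 2-bromo-4,6-dihydroxybenzaldehyde, via iminium chloride 15 (not isolated)
Conditions: POCl3, DMF, MeCN, 0 °C to rt; then H2O, 50 °C
Reagents that add atoms: N,N-dimethylformamide, CN(C)C=O; water, O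
Why: Vilsmeier–Haack formylation para to one OH and ortho to the other (next to Br), the same site as in the orcinol → orcylaldehyde case.

Step 8
Reactants: 16 2-bromo-4,6-dihydroxybenzaldehyde
Product: 18 4-(benzyloxy)-2-bromo-6-methoxybenzaldehyde, via monobenzyl ether 17 (not isolated)
Conditions: BnBr (1.05 equiv), KHCO3, MeCN, 60 °C; then MeI, K2CO3, DMF, 50 °C
Reagents that add atoms: benzyl bromide, BrCc1ccccc1; iodomethane, CI
Why: Williamson etherification; the free para‑OH is benzylated first and the OH chelated to the aldehyde is methylated second, which differentiates the two ring M oxygens.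

Step 9
Reactants: 2 3-(benzyloxy)phenol; 18 4-(benzyloxy)-2-bromo-6-methoxybenzaldehyde
Product: 20 [4-(benzyloxy)-2-bromo-6-methoxyphenyl][4-(benzyloxy)-2-hydroxyphenyl]methanol (racemic), via magnesium phenoxide 19 (not isolated)
Conditions: EtMgBr (1.0 equiv), Et2O, 0 °C; then 18, toluene, rt; aqueous work-up
Reagents that add atoms: none
Why: Casiraghi ortho‑hydroxyalkylation; the magnesium phenoxide delivers the aldehyde through a chelated six‑membered transition state to the ortho carbon that is para to OBn.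

Step 10
Reactants: 20 benzhydrol; 10 enamide
Product: 23 (4S)-7-(benzyloxy)-2-[2-(benzyloxy)-4,5-dimethoxyphenyl]-4-[4-(benzyloxy)-2-bromo-6-methoxyphenyl]-4H-chromene, via o-quinone methide 21 (not isolated), via N-acetyl aminal 22 (not isolated)
Conditions: (R)-3,3'-bis(2,4,6-triisopropylphenyl)-1,1'-binaphthyl-2,2'-diyl hydrogen phosphate ((R)-TRIP, 5 mol %), 4 Å molecular sieves, CH2Cl2, −20 °C to rt; then pyridinium p-toluenesulfonate (10 mol %), 40 °C
Reagents that add atoms: none
Why: chiral phosphoric acid catalysed conjugate addition of the enamide to the in situ o‑quinone methide with ring closure (formal [4+2]); the acid binds both partners and sets C4, and loss of acetamide gives the enol ether.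

Step 11
Reactants: 23 (4S)-4H-chromene
Product: 26 (3R,4S)-7-(benzyloxy)-3-[2-(benzyloxy)-4,5-dimethoxyphenyl]-4-[4-(benzyloxy)-2-bromo-6-methoxyphenyl]chroman-2-one, via ortho ester 24 (not isolated), via cis lactone 25 (not isolated)
Conditions: PhI(OH)OTs (1.15 equiv), MeOH/CH2Cl2 3:1, −20 to 0 °C; then H2O; then DBU (0.3 equiv), toluene, 60 °C
Reagents that add atoms: water, O
Why: Proposed new method: the trivalent iodine electrophile adds to C3 of the cyclic aryl enol ether anti to the C4 aryl and methanol traps the 2‑oxocarbenium as a ketal; the electron‑rich 2‑aryl group then migrates from the ketal carbon C2 to C3 with loss of PhI (phenonium‑type 1,2‑aryl shift pushed by two oxygen lone pairs) to a dialkoxycarbenium ion that is caught as the ortho ester and hydrolysed to the lactone; C4 is untouched and DBU equilibrates the now acidic C3–H to the trans‑diaryl lactone, so C3 is set relative to C4; the closest known reactions are the hypervalent‑iodine or Tl(NO3)3 2,3‑aryl migration of flavanones to isoflavones and the aryl ketone → α‑aryl ester oxidative rearrangement, neither shown on a 4‑substituted flav‑2‑ene.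

Step 12
Reactants: 26 trans-lactone
Product: 28 (3R,4S)-7-(benzyloxy)-3-[2-(benzyloxy)-4,5-dimethoxyphenyl]-4-[4-(benzyloxy)-2-bromo-6-methoxyphenyl]chroman, via lactol 27 (not isolated)
Conditions: iBu2AlH (1.1 equiv), CH2Cl2, −78 °C; then Et3SiH (4 equiv), BF3·OEt2 (2 equiv), −78 to −30 °C
Reagents that add atoms: none
Why: partial reduction of the aryl lactone to the lactol, then ionic hydrogenation of the derived oxocarbenium ion (reductive deoxygenation of a lactone to a cyclic ether); no stereocentre is created and the low temperature keeps the trans C3/C4 pair.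

Step 13
Reactants: 2 3-(benzyloxy)phenol; 29 3-bromoprop-1-yne
Product: 30 1-(benzyloxy)-3-(prop-2-yn-1-yloxy)benzene
Conditions: K2CO3, acetone, 56 °C
Reagents that add atoms: none
Why: Williamson etherification of the phenol with the propargylic bromide.

Step 14
Reactants: 30 aryl propargyl ether
Product: 31 7-(benzyloxy)-2H-chromene
Conditions: Ph3PAuNTf2 (2 mol %), CH2Cl2, rt
Reagents that add atoms: none
Why: gold‑catalysed 6‑endo intramolecular hydroarylation of the alkyne, mainly para to OBn (the minor 5‑benzyloxy isomer is removed by chromatography).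

Step 15
Reactants: 31 7-(benzyloxy)-2H-chromene
Product: 32 2-[(3S)-7-(benzyloxy)chroman-3-yl]-4,4,5,5-tetramethyl-1,3,2-dioxaborolane
Conditions: CuCl (5 mol %), DTBM-SEGPHOS (6 mol %; the enantiomer that gives the 3S boronate), NaOtBu (10 mol %), B2pin2 (1.1 equiv), MeOH (2 equiv), THF, rt
Reagents that add atoms: bis(pinacolato)diboron, CC1(C)OB(OC1(C)C)B1OC(C)(C)C(C)(C)O1
Why: copper‑catalysed enantioselective protoboration; ligand‑controlled syn addition of Cu–Bpin puts boron on C3 and copper on the benzylic C4, which methanol protonates, so the ligand sets C3.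

Step 16
Reactants: 28 aryl bromide; 32 (S)-3-borylchroman
Product: 35 (3R,4S)-7-(benzyloxy)-3-[2-(benzyloxy)-4,5-dimethoxyphenyl]-4-{4-(benzyloxy)-2-[(3R)-7-(benzyloxy)chroman-3-yl]-6-methoxyphenyl}chroman, via aryllithium 33 (not isolated), via boronate complex 34 (not isolated)
Conditions: t-BuLi (2.05 equiv), THF, −78 °C; then 32 (1.1 equiv), −78 °C; then NBS (1.2 equiv), THF, −78 °C to rt
Reagents that add atoms: none
Why: Br/Li exchange and boronate formation, then NBS bromination of the electron‑rich aryl ring of the boronate triggers a 1,2‑metallate rearrangement with retention at the migrating carbon and elimination (transition‑metal‑free stereospecific sp2–sp3 coupling), so (S)‑C–B becomes (R)‑C–aryl.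

Step 17
Reactants: 35 tetrabenzyl ether
Product: 36 (3R,4S)-3-(2-hydroxy-4,5-dimethoxyphenyl)-4-{4-hydroxy-2-[(3R)-7-hydroxychroman-3-yl]-6-methoxyphenyl}chroman-7-ol
Conditions: H2 (1 atm), 10% Pd/C, EtOAc/MeOH, rt
Reagents that add atoms: none
Why: hydrogenolysis of the four benzyl aryl ethers; the aryl methyl ethers and the three stereocentres are not affected.

**Compound list**

1 | resorcinol (benzene-1,3-diol) | Oc1cccc(O)c1 | starting material
2 | 3-(benzyloxy)phenol | Oc1cccc(OCc2ccccc2)c1 | intermediate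
3 | 1,4-benzoquinone | O=C1C=CC(=O)C=C1 | starting material
4 | benzene-1,2,4-triyl triacetate | CC(=O)Oc1ccc(OC(C)=O)c(OC(C)=O)c1 | intermediate
5 | 4-acetyl-5-hydroxy-1,2-phenylene diacetate (Fries diacetate) | CC(=O)Oc1cc(O)c(C(C)=O)cc1OC(C)=O | intermediate (not isolated)
6 | 1-(2,4,5-trihydroxyphenyl)ethan-1-one | CC(=O)c1cc(O)c(O)cc1O | intermediate
7 | 1-(2-hydroxy-4,5-dimethoxyphenyl)ethan-1-one | CC(=O)c1cc(OC)c(OC)cc1O | intermediate (not isolated)
8 | 1-[2-(benzyloxy)-4,5-dimethoxyphenyl]ethan-1-one | CC(=O)c1cc(OC)c(OC)cc1OCc1ccccc1 | intermediate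
9 | 1-[2-(benzyloxy)-4,5-dimethoxyphenyl]ethan-1-imine | CC(=N)c1cc(OC)c(OC)cc1OCc1ccccc1 | intermediate (not isolated)
10 | N-{1-[2-(benzyloxy)-4,5-dimethoxyphenyl]ethenyl}acetamide | CC(=O)NC(=C)c1cc(OC)c(OC)cc1OCc1ccccc1 | intermediate
11 | 3-bromophenol | Oc1cccc(Br)c1 | starting material
12 | (3-bromophenoxy)trimethylsilane | C[Si](C)(C)Oc1cccc(Br)c1 | intermediate (not isolated)
13 | 2-[3-bromo-5-(trimethylsilyloxy)phenyl]-4,4,5,5-tetramethyl-1,3,2-dioxaborolane | C[Si](C)(C)Oc1cc(Br)cc(c1)B1OC(C)(C)C(C)(C)O1 | intermediate (not isolated)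
14 | 5-bromobenzene-1,3-diol | Oc1cc(O)cc(Br)c1 | intermediate
15 | N-[(2-bromo-4,6-dihydroxyphenyl)methylidene]-N-methylmethanaminium chloride | C[N+](C)=Cc1c(O)cc(O)cc1Br.[Cl-] | intermediate (not isolated)
16 | 2-bromo-4,6-dihydroxybenzaldehyde | O=Cc1c(O)cc(O)cc1Br | intermediate
17 | 4-(benzyloxy)-2-bromo-6-hydroxybenzaldehyde | O=Cc1c(O)cc(OCc2ccccc2)cc1Br | intermediate (not isolated)
18 | 4-(benzyloxy)-2-bromo-6-methoxybenzaldehyde | COc1cc(OCc2ccccc2)cc(Br)c1C=O | intermediate
19 | [3-(benzyloxy)phenoxy]magnesium bromide | Br[Mg]Oc1cccc(OCc2ccccc2)c1 | intermediate (not isolated)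
20 | [4-(benzyloxy)-2-bromo-6-methoxyphenyl][4-(benzyloxy)-2-hydroxyphenyl]methanol (racemic) | COc1cc(OCc2ccccc2)cc(Br)c1C(O)c1ccc(OCc2ccccc2)cc1O | intermediate
21 | 3-(benzyloxy)-6-{[4-(benzyloxy)-2-bromo-6-methoxyphenyl]methylidene}cyclohexa-2,4-dien-1-one (o-quinone methide) | O=C1C=C(OCc2ccccc2)C=CC1=Cc1c(OC)cc(OCc2ccccc2)cc1Br | intermediate (not isolated)
22 | N-{(4S)-7-(benzyloxy)-2-[2-(benzyloxy)-4,5-dimethoxyphenyl]-4-[4-(benzyloxy)-2-bromo-6-methoxyphenyl]chroman-2-yl}acetamide (C2 epimers) | COc1cc(OCc2ccccc2)c(C3(NC(C)=O)C[C@H](c4c(OC)cc(OCc5ccccc5)cc4Br)c4ccc(OCc5ccccc5)cc4O3)cc1OC | intermediate (not isolated)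
23 | (4S)-7-(benzyloxy)-2-[2-(benzyloxy)-4,5-dimethoxyphenyl]-4-[4-(benzyloxy)-2-bromo-6-methoxyphenyl]-4H-chromene | COc1cc(OCc2ccccc2)c(C3=C[C@H](c4c(OC)cc(OCc5ccccc5)cc4Br)c4ccc(OCc5ccccc5)cc4O3)cc1OC | intermediate
24 | (3S,4S)-7-(benzyloxy)-3-[2-(benzyloxy)-4,5-dimethoxyphenyl]-4-[4-(benzyloxy)-2-bromo-6-methoxyphenyl]-2,2-dimethoxychroman (ortho ester) | COc1cc(OCc2ccccc2)c([C@H]3C(OC)(OC)Oc4cc(OCc5ccccc5)ccc4[C@H]3c3c(OC)cc(OCc4ccccc4)cc3Br)cc1OC | intermediate (not isolated)
25 | (3S,4S)-7-(benzyloxy)-3-[2-(benzyloxy)-4,5-dimethoxyphenyl]-4-[4-(benzyloxy)-2-bromo-6-methoxyphenyl]chroman-2-one (cis lactone) | COc1cc(OCc2ccccc2)c([C@H]3C(=O)Oc4cc(OCc5ccccc5)ccc4[C@H]3c3c(OC)cc(OCc4ccccc4)cc3Br)cc1OC | intermediate (not isolated)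
26 | (3R,4S)-7-(benzyloxy)-3-[2-(benzyloxy)-4,5-dimethoxyphenyl]-4-[4-(benzyloxy)-2-bromo-6-methoxyphenyl]chroman-2-one (trans lactone) | COc1cc(OCc2ccccc2)c([C@@H]3C(=O)Oc4cc(OCc5ccccc5)ccc4[C@H]3c3c(OC)cc(OCc4ccccc4)cc3Br)cc1OC | intermediate
27 | (3R,4S)-7-(benzyloxy)-3-[2-(benzyloxy)-4,5-dimethoxyphenyl]-4-[4-(benzyloxy)-2-bromo-6-methoxyphenyl]chroman-2-ol (lactol, C2 epimers) | COc1cc(OCc2ccccc2)c([C@@H]3C(O)Oc4cc(OCc5ccccc5)ccc4[C@H]3c3c(OC)cc(OCc4ccccc4)cc3Br)cc1OC | intermediate (not isolated)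
28 | (3R,4S)-7-(benzyloxy)-3-[2-(benzyloxy)-4,5-dimethoxyphenyl]-4-[4-(benzyloxy)-2-bromo-6-methoxyphenyl]chroman | COc1cc(OCc2ccccc2)c([C@@H]3COc4cc(OCc5ccccc5)ccc4[C@H]3c3c(OC)cc(OCc4ccccc4)cc3Br)cc1OC | intermediate
29 | 3-bromoprop-1-yne (propargyl bromide) | C#CCBr | starting material
30 | 1-(benzyloxy)-3-(prop-2-yn-1-yloxy)benzene | C#CCOc1cccc(OCc2ccccc2)c1 | intermediate
31 | 7-(benzyloxy)-2H-chromene | C1=Cc2ccc(OCc3ccccc3)cc2OC1 | intermediate
32 | 2-[(3S)-7-(benzyloxy)chroman-3-yl]-4,4,5,5-tetramethyl-1,3,2-dioxaborolane | CC1(C)OB(OC1(C)C)[C@@H]1COc2cc(OCc3ccccc3)ccc2C1 | intermediate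
33 | aryllithium from 28 (Li in place of Br; 3R,4S) | COc1cc(OCc2ccccc2)c([C@@H]3COc4cc(OCc5ccccc5)ccc4[C@H]3c3c(OC)cc(OCc4ccccc4)cc3[Li])cc1OC | intermediate (not isolated)
34 | lithium aryl[(3S)-7-(benzyloxy)chroman-3-yl](pinacolato)borate | [Li+].COc1cc(OCc2ccccc2)c([C@@H]3COc4cc(OCc5ccccc5)ccc4[C@H]3c3c(OC)cc(OCc4ccccc4)cc3[B-]3(OC(C)(C)C(C)(C)O3)[C@@H]3COc4cc(OCc5ccccc5)ccc4C3)cc1OC | intermediate (not isolated)
35 | (3R,4S)-7-(benzyloxy)-3-[2-(benzyloxy)-4,5-dimethoxyphenyl]-4-{4-(benzyloxy)-2-[(3R)-7-(benzyloxy)chroman-3-yl]-6-methoxyphenyl}chroman | COc1cc(OCc2ccccc2)c([C@@H]3COc4cc(OCc5ccccc5)ccc4[C@H]3c3c(OC)cc(OCc4ccccc4)cc3[C@@H]3COc4cc(OCc5ccccc5)ccc4C3)cc1OC | intermediate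
36 | (3R,4S)-3-(2-hydroxy-4,5-dimethoxyphenyl)-4-{4-hydroxy-2-[(3R)-7-hydroxychroman-3-yl]-6-methoxyphenyl}chroman-7-ol (CNP0266829.1) | COc1cc(O)c([C@@H]2COc3cc(O)ccc3[C@H]2c2c(OC)cc(O)cc2[C@@H]2COc3cc(O)ccc3C2)cc1OC | target

**Step count and risk**

Total steps: 17. Longest linear sequence: 9 steps (steps 6, 7, 8, 9, 10, 11, 12, 16, 17 from 3‑bromophenol; equally steps 2, 3, 4, 5, 10, 11, 12, 16, 17 from 1,4‑benzoquinone).

Steps most likely to fail:

1. Step 11 (the proposed oxidative 2→3 aryl shift). Risks are over‑oxidation of the 4H‑chromene to the flavylium ion, α‑oxygenation instead of migration, or oxidation of the electron‑rich rings. The fallback uses known chemistry, sets out from ketone 8 and benzhydrol 20, and comes back at lactol 27. Ketone 8 undergoes the established Tl(NO3)3·3H2O / HC(OMe)3–MeOH rearrangement of aryl methyl ketones to methyl 2-[2-(benzyloxy)-4,5-dimethoxyphenyl]acetate F1. iBu2AlH at −78 °C then gives 2-[2-(benzyloxy)-4,5-dimethoxyphenyl]acetaldehyde F2. F2 and 20 are combined under enamine catalysis ((R)-α,α-diphenylprolinol trimethylsilyl ether, PhCO2H) in the known formal [4+2] of aldehydes with o‑quinone methides, which gives the trans‑3,4‑diaryl lactol 27 directly; 27 is reduced with Et3SiH/BF3·OEt2 as in step 12.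

2. Step 16 (boronate coupling with a hindered, ortho‑substituted aryllithium). Risks are slow boronate formation and bromination of the other electron‑rich rings by NBS. The fallback sets out from 2H‑chromene 31 and bromide 28 and comes back at 35. Bromine adds to 31 to give trans-3,4-dibromo-7-(benzyloxy)chroman F5, and DBU eliminates HBr to 7-(benzyloxy)-3-bromo-2H-chromene F6. Bromide 28 is converted (B2pin2, Pd(dppf)Cl2, KOAc) into the aryl pinacol boronate F7. Suzuki coupling of F6 and F7 (Pd(OAc)2, SPhos, K3PO4) gives the isoflav‑3‑ene F8. Ir‑catalysed asymmetric hydrogenation of F8 ([Ir(cod)(phosphine–oxazoline)]BArF, H2 50 bar) sets the lower C3 and gives 35.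

3. Step 10 (chiral phosphoric acid catalysed annulation with a 2,6‑disubstituted aryl on the quinone methide). Risks are low ee or bis‑arylmethane by‑products. The fallback sets out from ketone 8, aldehyde 18 and phenol 2 and comes back at 23. Claisen–Schmidt condensation of 8 and 18 (Ba(OH)2·8H2O, MeOH) gives (E)-1-[2-(benzyloxy)-4,5-dimethoxyphenyl]-3-[4-(benzyloxy)-2-bromo-6-methoxyphenyl]prop-2-en-1-one F3. TfOH‑catalysed Friedel–Crafts Michael addition and cyclodehydration with 2 gives the racemic 4H‑chromene F4. Preparative chiral supercritical‑fluid chromatography of F4 delivers (4S)‑23.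

Further compounds
F1 | step 11 | methyl 2-[2-(benzyloxy)-4,5-dimethoxyphenyl]acetate | COC(=O)Cc1cc(OC)c(OC)cc1OCc1ccccc1
F2 | step 11 | 2-[2-(benzyloxy)-4,5-dimethoxyphenyl]acetaldehyde | O=CCc1cc(OC)c(OC)cc1OCc1ccccc1
F3 | step 10 | (E)-1-[2-(benzyloxy)-4,5-dimethoxyphenyl]-3-[4-(benzyloxy)-2-bromo-6-methoxyphenyl]prop-2-en-1-one | COc1cc(OCc2ccccc2)cc(Br)c1/C=C/C(=O)c1cc(OC)c(OC)cc1OCc1ccccc1
F4 | step 10 | racemic 7-(benzyloxy)-2-[2-(benzyloxy)-4,5-dimethoxyphenyl]-4-[4-(benzyloxy)-2-bromo-6-methoxyphenyl]-4H-chromene | COc1cc(OCc2ccccc2)c(C3=CC(c4c(OC)cc(OCc5ccccc5)cc4Br)c4ccc(OCc5ccccc5)cc4O3)cc1OC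
F5 | step 16 | trans-3,4-dibromo-7-(benzyloxy)chroman (racemic) | BrC1COc2cc(OCc3ccccc3)ccc2C1Br
F6 | step 16 | 7-(benzyloxy)-3-bromo-2H-chromene | BrC1=Cc2ccc(OCc3ccccc3)cc2OC1
F7 | step 16 | aryl pinacol boronate from 28 (Bpin in place of Br; 3R,4S) | COc1cc(OCc2ccccc2)c([C@@H]3COc4cc(OCc5ccccc5)ccc4[C@H]3c3c(OC)cc(OCc4ccccc4)cc3B3OC(C)(C)C(C)(C)O3)cc1OC
F8 | step 16 | (3R,4S)-7-(benzyloxy)-3-[2-(benzyloxy)-4,5-dimethoxyphenyl]-4-{4-(benzyloxy)-2-[7-(benzyloxy)-2H-chromen-3-yl]-6-methoxyphenyl}chroman | COc1cc(OCc2ccccc2)c([C@@H]3COc4cc(OCc5ccccc5)ccc4[C@H]3c3c(OC)cc(OCc4ccccc4)cc3C3=Cc4ccc(OCc5ccccc5)cc4OC3)cc1OC
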